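The plan rests on cutting the unbranched, stereocentre-free tetracosanoyl chain between C10 and C11, a bond that can be made as an alkene and then saturated because no other group in the chain would be affected. Undec-10-enoic acid 1 is esterified with 2-phenylethanol 2 to give the terminal-alkene ester 3, which already carries C1–C10 and the phenethyl ester, whose benzene ring, the only ring, sits two carbons from the ester oxygen. Ruthenium-catalysed cross-metathesis of 3 with pentadec-1-ene 4 joins the fragments at C10=C11 in one operation with release of ethylene, giving alkene 5; hydrogenation over Pd/C then delivers target 6 without touching the homobenzylic C–O bond.

Key step: step 2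

Remark: chain carbons are numbered from the ester carbonyl (C1). The metathesis is under thermodynamic control and should give mainly the E alkene, which is drawn as 5. A minor amount of its Z isomer, of the same constitution, is expected to accompany it; it is not separated and is converted into the same saturated ester in step 3.

Step 1
Reactants: 1 undec-10-enoic acid; 2 2-phenylethanol
Product: 3 2-phenylethyl undec-10-enoate
Conditions: 2 (1.1 equiv), p-TsOH·H2O (cat.), toluene, reflux, Dean–Stark trap
Reagents that add atoms: none
Why: Fischer esterification of an unhindered acid with a primary alcohol should go to completion when the water is removed azeotropically, and neither the isolated terminal alkene nor the phenyl ring is expected to react with catalytic sulfonic acid in toluene.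

Step 2
Reactants: 3 2-phenylethyl undec-10-enoate; 4 pentadec-1-ene
Product: 5 2-phenylethyl (E)-tetracos-10-enoate
Conditions: 4 (4 equiv), second-generation Grubbs catalyst (H2IMes)(PCy3)Cl2Ru=CHPh (2 mol%), 1,4-benzoquinone (10 mol%), CH2Cl2, reflux (40 °C), slow argon purge; then ethyl vinyl ether
Reagents that add atoms: none
Why: The ruthenium benzylidene is converted by a terminal alkene into an alkylidene, which adds to the partner alkene in a [2+2] fashion to give a ruthenacyclobutane; cycloreversion releases the C10=C11 alkene and a ruthenium methylidene, which takes up the next terminal alkene and expels ethylene, and the argon stream removes that ethylene and pulls the equilibria forward. The closest known reaction type is ruthenium-catalysed cross-metathesis of two unhindered terminal alkenes remote from any coordinating group, as practised on ω-unsaturated fatty esters and 1-alkenes. No ring is closed and no stereocentre is created; the only new element of geometry is the C10=C11 double bond, expected to be mainly E under thermodynamic control, and it needs no control because step 3 erases it. The selectivity that matters is cross-coupling against self-coupling, secured by charging 4 in fourfold excess and by the fact that both homodimers are still unhindered 1,2-disubstituted alkenes that re-enter the cycle by secondary metathesis, while the ester at C1 lies eight methylenes from the alkene and cannot chelate ruthenium. Positional integrity of the alkene matters equally, since a migrated double bond would lead to C23 and C25 homologues that could not be removed later, and 1,4-benzoquinone together with the mild temperature is there to intercept ruthenium hydride species. The monoester 5 should separate on silica from the non-polar octacos-14-ene and excess 4 and from the more polar diester homodimer of 3.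

Step 3
Reactants: 5 2-phenylethyl (E)-tetracos-10-enoate
Product: 6 2-phenylethyl tetracosanoate (target)
Conditions: H2 (1 atm), 10% Pd/C, EtOAc/THF, rt
Reagents that add atoms: none
Why: Heterogeneous catalytic hydrogenation should saturate the unhindered 1,2-disubstituted alkene, whichever its geometry, far faster than it attacks the benzene ring, and the ester C–O bond is homobenzylic, not benzylic, so hydrogenolysis is not expected.

Compound list
1 | undec-10-enoic acid | C=CCCCCCCCCC(=O)O | starting material
2 | 2-phenylethanol | OCCc1ccccc1 | starting material
3 | 2-phenylethyl undec-10-enoate | C=CCCCCCCCCC(=O)OCCc1ccccc1 | intermediate
4 | pentadec-1-ene | C=CCCCCCCCCCCCCC | starting material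
5 | 2-phenylethyl (E)-tetracos-10-enoate | CCCCCCCCCCCCC/C=C/CCCCCCCCC(=O)OCCc1ccccc1 | intermediate
6 | 2-phenylethyl tetracosanoate (phenylethyl n-tetracosanoate) | CCCCCCCCCCCCCCCCCCCCCCCC(=O)OCCc1ccccc1 | target

Total step count: 3
Longest linear sequence: 3 steps (1 → 3 → 5 → 6)

Steps most likely to fail, in order of risk

Step 2. Self-coupling of 3 may outrun cross-coupling, and ruthenium hydride species may move the double bond along the chain before or after metathesis, which would scramble the chain length. The fallback sets out from 3 and fixes the chain length by the reagents instead of by statistics. Ozonolysis of the terminal alkene (O3, CH2Cl2, −78 °C, then dimethyl sulfide) should give 2-phenylethyl 10-oxodecanoate F1. Separately, commercial tetradecyltriphenylphosphonium bromide is deprotonated with NaN(SiMe3)2 in THF to give tetradecylidene(triphenyl)phosphorane F2. Addition of F1 to F2 at −78 °C should form the same C10=C11 bond by a Wittig reaction, the non-stabilised ylide favouring the Z alkene, 2-phenylethyl (Z)-tetracos-10-enoate F3. Hydrogenation of F3 under the conditions of step 3 (H2, 10% Pd/C, EtOAc/THF, rt) should then saturate the chain, so that the fallback comes back to the route at 6.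

Step 3. Saturation may stall because traces of ruthenium or phosphine carried over from step 2 poison the palladium surface, or because the waxy substrate and product crystallise onto the catalyst; prolonged forcing could in turn begin to reduce the benzene ring. The fallback sets out from 5 and uses a metal-free reduction. Diimide F4, generated in the flask from p-toluenesulfonyl hydrazide and NaOAc in refluxing THF/water, should transfer two hydrogens to the alkene in a concerted syn fashion and leave the arene and the ester alone. The fallback comes back to the route at 6.

Step 1. Conversion may stop at the esterification equilibrium if water removal is inefficient, and long heating with acid may cause partial migration of the terminal double bond. The fallback sets out from 1 and replaces the equilibrium process by an irreversible acylation. Oxalyl chloride with catalytic DMF in CH2Cl2 should give undec-10-enoyl chloride F5, which acylates 2 in the presence of triethylamine and catalytic DMAP at 0 °C to rt. The fallback comes back to the route at 3.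

Further compounds
F1 | step 2 | 2-phenylethyl 10-oxodecanoate | O=CCCCCCCCCC(=O)OCCc1ccccc1
F2 | step 2 | tetradecylidene(triphenyl)phosphorane | CCCCCCCCCCCCCC=P(c1ccccc1)(c1ccccc1)c1ccccc1
F3 | step 2 | 2-phenylethyl (Z)-tetracos-10-enoate | CCCCCCCCCCCCC/C=C\CCCCCCCCC(=O)OCCc1ccccc1
F4 | step 3 | diimide | N=N
F5 | step 1 | undec-10-enoyl chloride | C=CCCCCCCCCC(=O)Cl
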